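Assumption: commercial (R)-(+)-citronellal of ≥97% ee is used. Positions are given in plakortolide numbering (C1 lactone C=O, C3 CH–O–O, C4 and C6 the methyl-bearing ring carbons, C8 the side-chain CHMe, C11=C12 and C15=C16 the alkenes); the target is 3S,4S,6R,8R,11E,15E.

**Retrosynthetic overview**
- Target ⇒ peroxylactone C11 aldehyde + tetrazolyl sulfone of (E)-5-phenylpent-4-en-1-ol (Julia–Kocienski, C11=C12 made last so the styrene never meets the cobalt/O2 step).
- 1,2-Dioxane (second ring) ⇒ intramolecular oxa-Michael addition of a C6 tertiary hydroperoxide to a butenolide; hydroperoxide ⇒ hydroperoxysilylation of a C6 exo-methylene.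
- Butenolide (first ring) ⇒ Z-selective olefination/lactonisation of an α-silyloxy aldehyde; exo-methylene ⇒ Wittig on the C6 ketone.
- Key C4–C5 bond ⇒ catalytic enantioselective Mukaiyama aldol of a methyl-ketone enolsilane with methyl pyruvate (sets C4).
- C8 comes from (R)-citronellal; C6 is formed unselectively and the epimers are separated after ring closure.

**Route**

Step 1
Reactants: 1 (R)-citronellal [(3R)-3,7-dimethyloct-6-enal]
Product: 2 (4R)-4,8-dimethylnon-7-en-2-ol (about 1:1 at C2)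
Conditions: MeMgBr, Et2O, 0 °C; aq. NH4Cl
Reagents that add atoms: methylmagnesium bromide, C[Mg]Br
Why: Grignard 1,2-addition to the aldehyde installs C5 as a methyl carbinol; C8 comes unchanged from the chiral pool and the new carbinol centre is irrelevant because it is oxidised in step 4.

Step 2
Reactants: 2 (4R)-4,8-dimethylnon-7-en-2-ol
Product: 4 (4R)-4-methylheptane-1,6-diol (both C6 epimers), via secondary ozonide 3 (not isolated)
Conditions: O3, CH2Cl2, −78 °C; then NaBH4, MeOH, −78 °C → rt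
Reagents that add atoms: ozone, [O-][O+]=O
Why: Ozonolysis with reductive NaBH4 work-up cleaves the only alkene and reduces the ozonide to the C11 primary alcohol, so no trisubstituted alkene remains to compete in the later cobalt step.

Step 3
Reactants: 4 (4R)-4-methylheptane-1,6-diol
Product: 5 (4R)-7-[(tert-butyldiphenylsilyl)oxy]-4-methylheptan-2-ol
Conditions: TBDPSCl (1.05 equiv), imidazole, CH2Cl2, 0 °C
Reagents that add atoms: tert-butyl(chloro)diphenylsilane, CC(C)(C)[Si](Cl)(c1ccccc1)c1ccccc1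
Why: Sterically controlled silyl ether formation: the bulky chlorosilane reacts with the primary hydroxyl much faster than with the secondary one, and TBDPS survives every acidic, basic and hydride step up to step 14.

Step 4
Reactants: 5 (4R)-7-[(tert-butyldiphenylsilyl)oxy]-4-methylheptan-2-ol
Product: 6 (4R)-7-[(tert-butyldiphenylsilyl)oxy]-4-methylheptan-2-one
Conditions: Dess–Martin periodinane, CH2Cl2, rt
Reagents that add atoms: none
Why: Dess–Martin oxidation gives the methyl ketone and removes the stereorandom carbinol centre without touching the silyl ether or the β-stereocentre C8.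

Step 5
Reactants: 6 (4R)-7-[(tert-butyldiphenylsilyl)oxy]-4-methylheptan-2-one
Product: 7 tert-butyl({(4R)-4-methyl-6-[(trimethylsilyl)oxy]hept-6-en-1-yl}oxy)diphenylsilane
Conditions: LiN(iPr)2, THF, −78 °C; Me3SiCl, −78 → 0 °C; non-aqueous work-up, used crude
Reagents that add atoms: chlorotrimethylsilane, C[Si](C)(C)Cl
Why: Kinetic deprotonation by the hindered lithium amide occurs at the methyl group and not at the β-branched C7 methylene, and O-silylation traps the terminal enolate as the enolsilane.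

Step 6
Reactants: 7 tert-butyl({(4R)-4-methyl-6-[(trimethylsilyl)oxy]hept-6-en-1-yl}oxy)diphenylsilane; 8 methyl pyruvate
Product: 10 methyl (2S,6R)-9-[(tert-butyldiphenylsilyl)oxy]-2-hydroxy-2,6-dimethyl-4-oxononanoate, via trimethylsilyl ether 9 (not isolated)
Conditions: Cu(OTf)2 (10 mol%), 2,2'-(propane-2,2-diyl)bis[(4S)-4-tert-butyl-4,5-dihydro-1,3-oxazole] (11 mol%), THF, −78 °C; then 1 M aq. HCl, rt
Reagents that add atoms: none
Why: Evans catalytic enantioselective Mukaiyama aldol addition: methyl pyruvate chelates the square-planar divalent copper bis(oxazoline) complex, a tert-butyl group blocks the re face of the ketone, and the enolsilane adds to the si face to form the C4–C5 bond and the (S)-tertiary carbinol C4 (the minor C4 epimer is a diastereomer and is removed downstream).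

Step 7
Reactants: 10 methyl (2S,6R)-9-[(tert-butyldiphenylsilyl)oxy]-2-hydroxy-2,6-dimethyl-4-oxononanoate
Product: 11 methyl (2S,6R)-9-[(tert-butyldiphenylsilyl)oxy]-2,6-dimethyl-4-oxo-2-[(triethylsilyl)oxy]nonanoate
Conditions: Et3SiOTf, 2,6-lutidine, CH2Cl2, −78 → 0 °C
Reagents that add atoms: triethylsilyl trifluoromethanesulfonate, CC[Si](CC)(CC)OS(=O)(=O)C(F)(F)F
Why: Silylation of the hindered tertiary alcohol with the silyl triflate protects it against retro-aldol cleavage in the basic steps that follow.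

Step 8
Reactants: 11 methyl (2S,6R)-9-[(tert-butyldiphenylsilyl)oxy]-2,6-dimethyl-4-oxo-2-[(triethylsilyl)oxy]nonanoate
Product: 12 methyl (2S,6R)-9-[(tert-butyldiphenylsilyl)oxy]-2,6-dimethyl-4-methylidene-2-[(triethylsilyl)oxy]nonanoate
Conditions: Ph3PCH3Br, KOtBu, THF, 0 °C → rt
Reagents that add atoms: methyltriphenylphosphonium bromide, C[P+](c1ccccc1)(c1ccccc1)c1ccccc1.[Br-]
Why: Wittig methylenation turns the C6 ketone into the 1,1-disubstituted alkene needed for hydroperoxidation, and the hindered α-quaternary methyl ester does not react with the ylide.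

Step 9
Reactants: 12 methyl (2S,6R)-9-[(tert-butyldiphenylsilyl)oxy]-2,6-dimethyl-4-methylidene-2-[(triethylsilyl)oxy]nonanoate
Product: 13 (2S,6R)-9-[(tert-butyldiphenylsilyl)oxy]-2,6-dimethyl-4-methylidene-2-[(triethylsilyl)oxy]nonanal
Conditions: iBu2AlH (1.2 equiv), CH2Cl2, −78 °C; aq. potassium sodium tartrate
Reagents that add atoms: none
Why: Partial ester reduction: at −78 °C the α-silyloxy ester gives a stable aluminium hemiacetal that collapses to the aldehyde only on work-up, and the aldehyde has no α-hydrogen so C4 cannot epimerise.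

Step 10
Reactants: 13 (2S,6R)-9-[(tert-butyldiphenylsilyl)oxy]-2,6-dimethyl-4-methylidene-2-[(triethylsilyl)oxy]nonanal; 14 methyl 2-[bis(2,2,2-trifluoroethoxy)phosphoryl]acetate
Product: 15 methyl (2Z,4S,8R)-11-[(tert-butyldiphenylsilyl)oxy]-4,8-dimethyl-6-methylidene-4-[(triethylsilyl)oxy]undec-2-enoate
Conditions: KN(SiMe3)2, 18-crown-6, THF, −78 °C
Reagents that add atoms: none
Why: Still–Gennari variant of the Horner–Wadsworth–Emmons olefination: the electron-poor phosphonate with a crown-separated potassium counter-ion eliminates under kinetic control to the (Z)-enoate, the geometry needed for lactonisation.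

Step 11
Reactants: 15 methyl (2Z,4S,8R)-11-[(tert-butyldiphenylsilyl)oxy]-4,8-dimethyl-6-methylidene-4-[(triethylsilyl)oxy]undec-2-enoate
Product: 17 (5S)-5-{(4R)-7-[(tert-butyldiphenylsilyl)oxy]-4-methyl-2-methylideneheptyl}-5-methylfuran-2(5H)-one, via hydroxy enoate 16 (not isolated)
Conditions: p-TsOH·H2O (0.3 equiv), MeOH, rt
Reagents that add atoms: none
Why: Acid-catalysed methanolysis of the tertiary triethylsilyl ether (TBDPS is stable) frees the C4 hydroxyl, which sits next to the (Z)-ester and lactonises spontaneously to the butenolide (first ring).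

Step 12
Reactants: 17 (5S)-5-{(4R)-7-[(tert-butyldiphenylsilyl)oxy]-4-methyl-2-methylideneheptyl}-5-methylfuran-2(5H)-one
Product: 18 (5S)-5-{(4R)-7-[(tert-butyldiphenylsilyl)oxy]-2,4-dimethyl-2-[(triethylsilyl)peroxy]heptyl}-5-methylfuran-2(5H)-one (about 1:1 at C6)
Conditions: Co(thd)2 (10 mol%; thd = 2,2,6,6-tetramethylheptane-3,5-dionate), O2 (1 atm), Et3SiH (2 equiv), ClCH2CH2Cl, rt
Reagents that add atoms: dioxygen, O=O; triethylsilane, CC[SiH](CC)CC
Why: Mukaiyama–Isayama hydroperoxysilylation: a cobalt hydride transfers a hydrogen atom to the terminal carbon of the electron-rich 1,1-disubstituted alkene and the tertiary C6 radical is trapped by O2 and silylated, while the conjugated, hindered butenolide alkene is left alone; the radical has no facial bias, so C6 forms as a near 1:1 mixture resolved in step 13.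

Step 13
Reactants: 18 (5S)-5-{(4R)-7-[(tert-butyldiphenylsilyl)oxy]-2,4-dimethyl-2-[(triethylsilyl)peroxy]heptyl}-5-methylfuran-2(5H)-one
Product: 20 (3R,4aS,7aS)-3-{(2R)-5-[(tert-butyldiphenylsilyl)oxy]-2-methylpentyl}-3,4a-dimethyltetrahydro-3H-furo[3,2-c][1,2]dioxin-6(4H)-one, via hydroperoxide 19 (not isolated)
Conditions: conc. HCl (cat.), MeOH, 0 °C; then Et2NH, CF3CH2OH, rt; SiO2 chromatography (removes the C6 epimer)
Reagents that add atoms: none
Why: Acidic methanolysis frees the hydroperoxide, which under amine catalysis undergoes intramolecular 6-exo oxa-Michael addition to the butenolide; the tether from C4 allows only cis ring fusion, so C3 is set as S by C4, and the (6R) bicycle is separated from its C6 epimer (second ring).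

Step 14
Reactants: 20 (3R,4aS,7aS)-3-{(2R)-5-[(tert-butyldiphenylsilyl)oxy]-2-methylpentyl}-3,4a-dimethyltetrahydro-3H-furo[3,2-c][1,2]dioxin-6(4H)-one
Product: 21 (3R,4aS,7aS)-3-[(2R)-5-hydroxy-2-methylpentyl]-3,4a-dimethyltetrahydro-3H-furo[3,2-c][1,2]dioxin-6(4H)-one
Conditions: HF·pyridine, pyridine, THF, 0 °C → rt
Reagents that add atoms: none
Why: Fluoride-mediated desilylation under buffered, weakly acidic conditions removes TBDPS without harming the dialkyl peroxide or the lactone.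

Step 15
Reactants: 21 (3R,4aS,7aS)-3-[(2R)-5-hydroxy-2-methylpentyl]-3,4a-dimethyltetrahydro-3H-furo[3,2-c][1,2]dioxin-6(4H)-one
Product: 22 (4R)-5-[(3R,4aS,7aS)-3,4a-dimethyl-6-oxotetrahydro-3H-furo[3,2-c][1,2]dioxin-3-yl]-4-methylpentanal
Conditions: Dess–Martin periodinane, CH2Cl2, 0 °C → rt
Reagents that add atoms: none
Why: Dess–Martin oxidation is neutral and non-reducing, so the primary alcohol becomes the C11 aldehyde while the O–O bond and lactone survive.

Step 16
Reactants: 23 1-phenylprop-2-en-1-ol (racemic); 24 triethyl orthoacetate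
Product: 26 ethyl (4E)-5-phenylpent-4-enoate, via ketene acetal 25 (not isolated)
Conditions: EtCO2H (cat.), 140 °C, EtOH distilled off
Reagents that add atoms: none
Why: Johnson–Claisen rearrangement: the mixed ketene acetal rearranges through a chair transition state with phenyl equatorial, giving the conjugated (E)-styrene.

Step 17
Reactants: 26 ethyl (4E)-5-phenylpent-4-enoate
Product: 27 (4E)-5-phenylpent-4-en-1-ol
Conditions: LiAlH4, THF, 0 °C
Reagents that add atoms: none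
Why: Hydride reduction of the ester to the primary alcohol; the unconjugated styrene is inert to LiAlH4.

Step 18
Reactants: 27 (4E)-5-phenylpent-4-en-1-ol; 28 1-phenyl-1H-tetrazole-5-thiol
Product: 29 1-phenyl-5-{[(4E)-5-phenylpent-4-en-1-yl]sulfanyl}-1H-tetrazole
Conditions: PPh3, iPrO2CN=NCO2iPr, THF, 0 °C → rt
Reagents that add atoms: none
Why: Mitsunobu thioetherification of the primary alcohol with the acidic heteroaryl thiol.

Step 19
Reactants: 29 1-phenyl-5-{[(4E)-5-phenylpent-4-en-1-yl]sulfanyl}-1H-tetrazole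
Product: 30 1-phenyl-5-{[(4E)-5-phenylpent-4-en-1-yl]sulfonyl}-1H-tetrazole
Conditions: (NH4)6Mo7O24·4H2O (10 mol%), 30% aq. H2O2, EtOH, 0 °C → rt
Reagents that add atoms: hydrogen peroxide, OO
Why: Molybdate-catalysed peroxide oxidation converts the sulfide into the sulfone and is chemoselective for sulfur over the styrene.

Step 20
Reactants: 22 (4R)-5-[(3R,4aS,7aS)-3,4a-dimethyl-6-oxotetrahydro-3H-furo[3,2-c][1,2]dioxin-3-yl]-4-methylpentanal; 30 1-phenyl-5-{[(4E)-5-phenylpent-4-en-1-yl]sulfonyl}-1H-tetrazole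
Product: 31 (3R,4aS,7aS)-3,4a-dimethyl-3-[(2R,5E,9E)-2-methyl-10-phenyldeca-5,9-dien-1-yl]tetrahydro-3H-furo[3,2-c][1,2]dioxin-6(4H)-one (target)
Conditions: 30 (1.3 equiv), KN(SiMe3)2 (1.2 equiv), DME, −60 °C, 30 min; then 22, −60 °C → rt
Reagents that add atoms: none
Why: Julia–Kocienski olefination: the pre-formed sulfonyl carbanion (no free amide base) adds to the aldehyde faster than it can deprotonate the β-peroxy lactone, and Smiles rearrangement with anti elimination gives the (11E)-alkene (typically ≥9:1), completing the target.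

**Compound list**
1 | (R)-citronellal | C[C@H](CCC=C(C)C)CC=O | starting material
2 | (4R)-4,8-dimethylnon-7-en-2-ol (C2 epimers) | C[C@H](CCC=C(C)C)CC(C)O | intermediate
3 | 5-[(3R)-5-hydroxy-3-methylhexyl]-3,3-dimethyl-1,2,4-trioxolane (secondary ozonide) | C[C@H](CCC1OOC(C)(C)O1)CC(C)O | intermediate
4 | (4R)-4-methylheptane-1,6-diol (C6 epimers) | C[C@H](CCCO)CC(C)O | intermediate
5 | (4R)-7-[(tert-butyldiphenylsilyl)oxy]-4-methylheptan-2-ol | C[C@H](CCCO[Si](c1ccccc1)(c1ccccc1)C(C)(C)C)CC(C)O | intermediate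
6 | (4R)-7-[(tert-butyldiphenylsilyl)oxy]-4-methylheptan-2-one | C[C@H](CCCO[Si](c1ccccc1)(c1ccccc1)C(C)(C)C)CC(C)=O | intermediate
7 | tert-butyl({(4R)-4-methyl-6-[(trimethylsilyl)oxy]hept-6-en-1-yl}oxy)diphenylsilane | C[C@H](CCCO[Si](c1ccccc1)(c1ccccc1)C(C)(C)C)CC(=C)O[Si](C)(C)C | intermediate
8 | methyl pyruvate | COC(=O)C(C)=O | starting material
9 | methyl (2S,6R)-9-[(tert-butyldiphenylsilyl)oxy]-2,6-dimethyl-4-oxo-2-[(trimethylsilyl)oxy]nonanoate | C[C@H](CCCO[Si](c1ccccc1)(c1ccccc1)C(C)(C)C)CC(=O)C[C@](C)(O[Si](C)(C)C)C(=O)OC | intermediate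
10 | methyl (2S,6R)-9-[(tert-butyldiphenylsilyl)oxy]-2-hydroxy-2,6-dimethyl-4-oxononanoate | C[C@H](CCCO[Si](c1ccccc1)(c1ccccc1)C(C)(C)C)CC(=O)C[C@](C)(O)C(=O)OC | intermediate
11 | methyl (2S,6R)-9-[(tert-butyldiphenylsilyl)oxy]-2,6-dimethyl-4-oxo-2-[(triethylsilyl)oxy]nonanoate | C[C@H](CCCO[Si](c1ccccc1)(c1ccccc1)C(C)(C)C)CC(=O)C[C@](C)(O[Si](CC)(CC)CC)C(=O)OC | intermediate
12 | methyl (2S,6R)-9-[(tert-butyldiphenylsilyl)oxy]-2,6-dimethyl-4-methylidene-2-[(triethylsilyl)oxy]nonanoate | C[C@H](CCCO[Si](c1ccccc1)(c1ccccc1)C(C)(C)C)CC(=C)C[C@](C)(O[Si](CC)(CC)CC)C(=O)OC | intermediate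
13 | (2S,6R)-9-[(tert-butyldiphenylsilyl)oxy]-2,6-dimethyl-4-methylidene-2-[(triethylsilyl)oxy]nonanal | C[C@H](CCCO[Si](c1ccccc1)(c1ccccc1)C(C)(C)C)CC(=C)C[C@](C)(O[Si](CC)(CC)CC)C=O | intermediate
14 | methyl 2-[bis(2,2,2-trifluoroethoxy)phosphoryl]acetate | COC(=O)CP(=O)(OCC(F)(F)F)OCC(F)(F)F | starting material
15 | methyl (2Z,4S,8R)-11-[(tert-butyldiphenylsilyl)oxy]-4,8-dimethyl-6-methylidene-4-[(triethylsilyl)oxy]undec-2-enoate | C[C@H](CCCO[Si](c1ccccc1)(c1ccccc1)C(C)(C)C)CC(=C)C[C@](C)(O[Si](CC)(CC)CC)/C=C\C(=O)OC | intermediate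
16 | methyl (2Z,4S,8R)-11-[(tert-butyldiphenylsilyl)oxy]-4-hydroxy-4,8-dimethyl-6-methylideneundec-2-enoate | C[C@H](CCCO[Si](c1ccccc1)(c1ccccc1)C(C)(C)C)CC(=C)C[C@](C)(O)/C=C\C(=O)OC | intermediate
17 | (5S)-5-{(4R)-7-[(tert-butyldiphenylsilyl)oxy]-4-methyl-2-methylideneheptyl}-5-methylfuran-2(5H)-one | C[C@H](CCCO[Si](c1ccccc1)(c1ccccc1)C(C)(C)C)CC(=C)C[C@]1(C)OC(=O)C=C1 | intermediate
18 | (5S)-5-{(4R)-7-[(tert-butyldiphenylsilyl)oxy]-2,4-dimethyl-2-[(triethylsilyl)peroxy]heptyl}-5-methylfuran-2(5H)-one (C6 epimers) | C[C@H](CCCO[Si](c1ccccc1)(c1ccccc1)C(C)(C)C)CC(C)(OO[Si](CC)(CC)CC)C[C@]1(C)OC(=O)C=C1 | intermediate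
19 | (5S)-5-{(4R)-7-[(tert-butyldiphenylsilyl)oxy]-2-hydroperoxy-2,4-dimethylheptyl}-5-methylfuran-2(5H)-one (C6 epimers) | C[C@H](CCCO[Si](c1ccccc1)(c1ccccc1)C(C)(C)C)CC(C)(OO)C[C@]1(C)OC(=O)C=C1 | intermediate
20 | (3R,4aS,7aS)-3-{(2R)-5-[(tert-butyldiphenylsilyl)oxy]-2-methylpentyl}-3,4a-dimethyltetrahydro-3H-furo[3,2-c][1,2]dioxin-6(4H)-one | C[C@H](CCCO[Si](c1ccccc1)(c1ccccc1)C(C)(C)C)C[C@]1(C)C[C@]2(C)OC(=O)C[C@@H]2OO1 | intermediate
21 | (3R,4aS,7aS)-3-[(2R)-5-hydroxy-2-methylpentyl]-3,4a-dimethyltetrahydro-3H-furo[3,2-c][1,2]dioxin-6(4H)-one | C[C@H](CCCO)C[C@]1(C)C[C@]2(C)OC(=O)C[C@@H]2OO1 | intermediate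
22 | (4R)-5-[(3R,4aS,7aS)-3,4a-dimethyl-6-oxotetrahydro-3H-furo[3,2-c][1,2]dioxin-3-yl]-4-methylpentanal | C[C@H](CCC=O)C[C@]1(C)C[C@]2(C)OC(=O)C[C@@H]2OO1 | intermediate
23 | 1-phenylprop-2-en-1-ol | C=CC(O)c1ccccc1 | starting material
24 | triethyl orthoacetate | CCOC(C)(OCC)OCC | starting material
25 | {1-[(1-ethoxyethenyl)oxy]prop-2-en-1-yl}benzene (ketene acetal) | C=CC(OC(=C)OCC)c1ccccc1 | intermediate
26 | ethyl (4E)-5-phenylpent-4-enoate | CCOC(=O)CC/C=C/c1ccccc1 | intermediate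
27 | (4E)-5-phenylpent-4-en-1-ol | OCCC/C=C/c1ccccc1 | intermediate
28 | 1-phenyl-1H-tetrazole-5-thiol | Sc1nnnn1-c1ccccc1 | starting material
29 | 1-phenyl-5-{[(4E)-5-phenylpent-4-en-1-yl]sulfanyl}-1H-tetrazole | c1ccccc1-n1nnnc1SCCC/C=C/c1ccccc1 | intermediate
30 | 1-phenyl-5-{[(4E)-5-phenylpent-4-en-1-yl]sulfonyl}-1H-tetrazole | O=S(=O)(CCC/C=C/c1ccccc1)c1nnnn1-c1ccccc1 | intermediate
31 | (3R,4aS,7aS)-3,4a-dimethyl-3-[(2R,5E,9E)-2-methyl-10-phenyldeca-5,9-dien-1-yl]tetrahydro-3H-furo[3,2-c][1,2]dioxin-6(4H)-one | C[C@H](CC/C=C/CC/C=C/c1ccccc1)C[C@]1(C)C[C@]2(C)OC(=O)C[C@@H]2OO1 | target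

**Totals**
Total step count: 20. Longest linear sequence: 16 steps (steps 1–15 and 20); the sulfone branch is steps 16–19.

**Three steps most likely to fail**

Step 6 (enantioselective aldol). The hindered ketone enolsilane may react slowly or with lower selectivity than simpler enolsilanes, and it is moisture-sensitive. The fallback sets out from 6 and comes back at 12, replacing the aldol by a carbonyl allylation with a stable, chromatographable nucleophile. Ketone 6 is treated with LiN(iPr)2 at −78 °C and PhN(SO2CF3)2 to give the kinetic enol triflate (4R)-7-[(tert-butyldiphenylsilyl)oxy]-4-methylhept-1-en-2-yl trifluoromethanesulfonate F1. Kumada coupling of F1 with Me3SiCH2MgCl and catalytic Pd(PPh3)4 gives the allylsilane tert-butyl({(4R)-4-methyl-6-[(trimethylsilyl)methyl]hept-6-en-1-yl}oxy)diphenylsilane F2. Hosomi–Sakurai allylation of methyl pyruvate 8 with F2 under the same copper bis(oxazoline) Lewis acid (SbF6 counter-ion, CH2Cl2, then aq. HCl) attacks the same si face and gives methyl (2S,6R)-9-[(tert-butyldiphenylsilyl)oxy]-2-hydroxy-2,6-dimethyl-4-methylidenenonanoate F3, with the C6 methylidene already in place. Silylation of F3 with Et3SiOTf and 2,6-lutidine gives 12.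

Step 12 (hydroperoxysilylation). The butenolide alkene may compete for the cobalt hydride, or the silyl peroxide may be over-reduced. The fallback sets out from 13 and comes back at 18, running the cobalt step on a substrate with no conjugated alkene. Aldol addition of the lithium enolate of methyl acetate (LiN(iPr)2, MeOAc, THF, −78 °C) to 13 gives methyl (4S,8R)-11-[(tert-butyldiphenylsilyl)oxy]-3-hydroxy-4,8-dimethyl-6-methylidene-4-[(triethylsilyl)oxy]undecanoate F4 (C3 epimers, irrelevant). p-TsOH·H2O in MeOH removes the triethylsilyl group and closes the saturated lactone (5S)-5-{(4R)-7-[(tert-butyldiphenylsilyl)oxy]-4-methyl-2-methylideneheptyl}-4-hydroxy-5-methyloxolan-2-one F5. The conditions of step 12 then give (5S)-5-{(4R)-7-[(tert-butyldiphenylsilyl)oxy]-2,4-dimethyl-2-[(triethylsilyl)peroxy]heptyl}-4-hydroxy-5-methyloxolan-2-one F6. MsCl and Et3N form the mesylate (2S)-2-{(4R)-7-[(tert-butyldiphenylsilyl)oxy]-2,4-dimethyl-2-[(triethylsilyl)peroxy]heptyl}-2-methyl-5-oxooxolan-3-yl methanesulfonate F7 in the flask, which eliminates (E1cB) to the butenolide 18.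

Step 20 (Julia–Kocienski on the β-peroxy lactone). The lactone enolate, if formed, would open or rearrange the peroxide. The fallback sets out from 17 and comes back at 31; it moves the olefination ahead of ring closure, where the substrate has no enolisable C–H next to the peroxide. HF·pyridine converts 17 into (5S)-5-[(4R)-7-hydroxy-4-methyl-2-methylideneheptyl]-5-methylfuran-2(5H)-one F8. The conditions of step 12 give (5S)-5-{(4R)-7-hydroxy-2,4-dimethyl-2-[(triethylsilyl)peroxy]heptyl}-5-methylfuran-2(5H)-one F9. Dess–Martin oxidation gives (4R)-4,6-dimethyl-7-[(2S)-2-methyl-5-oxo-2,5-dihydrofuran-2-yl]-6-[(triethylsilyl)peroxy]heptanal F10. Julia–Kocienski olefination of F10 with sulfone 30 (KN(SiMe3)2, DME, −60 °C) gives (5S)-5-{(4R,7E,11E)-2,4-dimethyl-12-phenyl-2-[(triethylsilyl)peroxy]dodeca-7,11-dien-1-yl}-5-methylfuran-2(5H)-one F11. Catalytic HCl in MeOH frees (5S)-5-[(4R,7E,11E)-2-hydroperoxy-2,4-dimethyl-12-phenyldodeca-7,11-dien-1-yl]-5-methylfuran-2(5H)-one F12, which closes with Et2NH in CF3CH2OH to 31; the C6 epimer is then removed at the final stage.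

**Further compounds**
F1 | step 6 | (4R)-7-[(tert-butyldiphenylsilyl)oxy]-4-methylhept-1-en-2-yl trifluoromethanesulfonate | C[C@H](CCCO[Si](c1ccccc1)(c1ccccc1)C(C)(C)C)CC(=C)OS(=O)(=O)C(F)(F)F
F2 | step 6 | tert-butyl({(4R)-4-methyl-6-[(trimethylsilyl)methyl]hept-6-en-1-yl}oxy)diphenylsilane | C[C@H](CCCO[Si](c1ccccc1)(c1ccccc1)C(C)(C)C)CC(=C)C[Si](C)(C)C
F3 | step 6 | methyl (2S,6R)-9-[(tert-butyldiphenylsilyl)oxy]-2-hydroxy-2,6-dimethyl-4-methylidenenonanoate | C[C@H](CCCO[Si](c1ccccc1)(c1ccccc1)C(C)(C)C)CC(=C)C[C@](C)(O)C(=O)OC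
F4 | step 12 | methyl (4S,8R)-11-[(tert-butyldiphenylsilyl)oxy]-3-hydroxy-4,8-dimethyl-6-methylidene-4-[(triethylsilyl)oxy]undecanoate | C[C@H](CCCO[Si](c1ccccc1)(c1ccccc1)C(C)(C)C)CC(=C)C[C@](C)(O[Si](CC)(CC)CC)C(O)CC(=O)OC
F5 | step 12 | (5S)-5-{(4R)-7-[(tert-butyldiphenylsilyl)oxy]-4-methyl-2-methylideneheptyl}-4-hydroxy-5-methyloxolan-2-one | C[C@H](CCCO[Si](c1ccccc1)(c1ccccc1)C(C)(C)C)CC(=C)C[C@]1(C)OC(=O)CC1O
F6 | step 12 | (5S)-5-{(4R)-7-[(tert-butyldiphenylsilyl)oxy]-2,4-dimethyl-2-[(triethylsilyl)peroxy]heptyl}-4-hydroxy-5-methyloxolan-2-one | C[C@H](CCCO[Si](c1ccccc1)(c1ccccc1)C(C)(C)C)CC(C)(OO[Si](CC)(CC)CC)C[C@]1(C)OC(=O)CC1O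
F7 | step 12 | (2S)-2-{(4R)-7-[(tert-butyldiphenylsilyl)oxy]-2,4-dimethyl-2-[(triethylsilyl)peroxy]heptyl}-2-methyl-5-oxooxolan-3-yl methanesulfonate | C[C@H](CCCO[Si](c1ccccc1)(c1ccccc1)C(C)(C)C)CC(C)(OO[Si](CC)(CC)CC)C[C@]1(C)OC(=O)CC1OS(C)(=O)=O
F8 | step 20 | (5S)-5-[(4R)-7-hydroxy-4-methyl-2-methylideneheptyl]-5-methylfuran-2(5H)-one | C[C@H](CCCO)CC(=C)C[C@]1(C)OC(=O)C=C1
F9 | step 20 | (5S)-5-{(4R)-7-hydroxy-2,4-dimethyl-2-[(triethylsilyl)peroxy]heptyl}-5-methylfuran-2(5H)-one | C[C@H](CCCO)CC(C)(OO[Si](CC)(CC)CC)C[C@]1(C)OC(=O)C=C1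
F10 | step 20 | (4R)-4,6-dimethyl-7-[(2S)-2-methyl-5-oxo-2,5-dihydrofuran-2-yl]-6-[(triethylsilyl)peroxy]heptanal | C[C@H](CCC=O)CC(C)(OO[Si](CC)(CC)CC)C[C@]1(C)OC(=O)C=C1
F11 | step 20 | (5S)-5-{(4R,7E,11E)-2,4-dimethyl-12-phenyl-2-[(triethylsilyl)peroxy]dodeca-7,11-dien-1-yl}-5-methylfuran-2(5H)-one | C[C@H](CC/C=C/CC/C=C/c1ccccc1)CC(C)(OO[Si](CC)(CC)CC)C[C@]1(C)OC(=O)C=C1
F12 | step 20 | (5S)-5-[(4R,7E,11E)-2-hydroperoxy-2,4-dimethyl-12-phenyldodeca-7,11-dien-1-yl]-5-methylfuran-2(5H)-one | C[C@H](CC/C=C/CC/C=C/c1ccccc1)CC(C)(OO)C[C@]1(C)OC(=O)C=C1
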